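Retrosynthesis: the C6=C7/C8=C17 diene is traced back (1,4-elimination, 1,2-reduction, dehydration) to a 7-hydroxy-8-carbaldehyde, and ring B is then cut at C9–C10 and at C7–C8.
The cut is possible because quaternary C10 with its methyl C20 is the hydrogen adduct of a methylidene group on ring A, C9 is the β-carbon of an enal whose α-carbon and formyl carbon are C8 and C17, and C7 is an aldehyde on the C5 arm.
Forward: the ring A aldehyde (six steps from 3-methylcyclohex-2-en-1-one) and the side-chain dienal (two steps from methyl geranate) are joined in one operation that closes ring B; four steps then turn the aldol into the diene.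
Stereochemistry: C4 comes from a ligand-controlled copper-catalysed conjugate addition and C5 from allylation of the resulting enolate anti to the silylmethyl group. C10 and C9 come from substrate control in the annulation (bond formation anti to the C5 arm, chain equatorial), and the 13E olefin from methyl geranate.

Key step: step 9

Assumption: atoms carry labdane numbers (C18 = acetoxymethyl carbon on C4, C20 = methyl on C10, C17 = methylidene carbon on C8). The carbene precursor L of step 1 is 1-(1-hydroxy-4-methylpentan-2-yl)-3-(2,4,6-trimethylphenyl)-4,5-dihydroimidazolium hexafluorophosphate, taken as the enantiomer that gives the 3S quaternary carbon; its sense of induction with this Grignard reagent has to be checked on the first run.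

Step 1
Reactants: 1 3-methylcyclohex-2-en-1-one; 2 (chloromethyl)dimethyl(phenyl)silane; 3 allyl bromide
Product: 6 (2R,3S)-3-{[dimethyl(phenyl)silyl]methyl}-3-methyl-2-(prop-2-en-1-yl)cyclohexan-1-one, via Grignard reagent 4 (not isolated), via magnesium enolate 5 (not isolated)
Conditions: 2, Mg, Et2O, reflux; Cu(OTf)2 (3 mol %), L (4 mol %), then 1, Et2O, −30 → 0 °C; then 3 (3 equiv), DMPU, THF, −30 °C → rt
Reagents that add atoms: none
Why: Copper–carbene-catalysed asymmetric conjugate addition of the Grignard reagent to the β,β-disubstituted enone should set the quaternary carbon C4 under ligand control, and the magnesium enolate is then allylated at C5 on the face anti to the bulky silylmethyl group (conjugate addition–enolate trapping), which places allyl cis to the C4 methyl.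

Step 2
Reactants: 6 (2R,3S)-3-{[dimethyl(phenyl)silyl]methyl}-3-methyl-2-(prop-2-en-1-yl)cyclohexan-1-one
Product: 8 (2R,3S)-2-(2,2-dimethoxyethyl)-3-{[dimethyl(phenyl)silyl]methyl}-3-methylcyclohexan-1-one, via keto aldehyde 7 (not isolated)
Conditions: O3, CH2Cl2/MeOH 4:1, Sudan Red 7B, −78 °C; Me2S, −78 °C → rt; then HC(OMe)3, CeCl3·7H2O (10 mol %), MeOH, rt
Reagents that add atoms: methanol, CO; trimethyl orthoformate, COC(OC)OC
Why: Ozonolysis with reductive work-up cleaves the only alkene (the aryl–silicon unit reacts far more slowly), and lanthanide-catalysed chemoselective acetalisation then protects the aldehyde beside the hindered ketone under neutral conditions that leave C5 untouched.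

Step 3
Reactants: 8 (2R,3S)-2-(2,2-dimethoxyethyl)-3-{[dimethyl(phenyl)silyl]methyl}-3-methylcyclohexan-1-one
Product: 9 {[(1S,2S)-2-(2,2-dimethoxyethyl)-1-methyl-3-methylidenecyclohexyl]methyl}dimethyl(phenyl)silane
Conditions: Cp2TiMe2 (3 equiv), toluene, 70 °C, dark
Reagents that add atoms: dimethyltitanocene (Cp2TiMe2), C[Ti](C)(C1C=CC=C1)C1C=CC=C1
Why: Petasis methylenation: on heating, Cp2TiMe2 gives the titanocene methylidene, which olefinates the hindered ketone through an oxatitanacyclobutane without any base, so the α-stereocentre C5 is not epimerised and acetal and silane are inert.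

Step 4
Reactants: 9 {[(1S,2S)-2-(2,2-dimethoxyethyl)-1-methyl-3-methylidenecyclohexyl]methyl}dimethyl(phenyl)silane
Product: 10 [(1S,2S)-2-(2,2-dimethoxyethyl)-1-methyl-3-methylidenecyclohexyl]methanol
Conditions: t-BuOOH, KH, NMP, 0 °C → rt; then TBAF, 70 °C
Reagents that add atoms: tert-butyl hydroperoxide, CC(C)(C)OO
Why: Tamao–Fleming oxidation in its basic peroxide form: the tert-butyl peroxide anion attacks silicon, phenyl and then the primary alkyl group migrate from silicon to oxygen and fluoride cleaves the Si–O bond, and because no acid or electrophile is present the 1,1-disubstituted alkene and the acetal should survive.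

Step 5
Reactants: 10 [(1S,2S)-2-(2,2-dimethoxyethyl)-1-methyl-3-methylidenecyclohexyl]methanol
Product: 11 [(1S,2S)-2-(2,2-dimethoxyethyl)-1-methyl-3-methylidenecyclohexyl]methyl acetate
Conditions: Ac2O, pyridine, DMAP (cat.), CH2Cl2, rt
Reagents that add atoms: acetic anhydride, CC(=O)OC(C)=O
Why: DMAP-catalysed acylation of the primary neopentyl alcohol is routine, and the acetal and the alkene are inert to the basic medium.

Step 6
Reactants: 11 [(1S,2S)-2-(2,2-dimethoxyethyl)-1-methyl-3-methylidenecyclohexyl]methyl acetate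
Product: 12 [(1S,2S)-1-methyl-3-methylidene-2-(2-oxoethyl)cyclohexyl]methyl acetate (C5 arm cis to the C4 methyl, trans to the acetoxymethyl group)
Conditions: PPTS (20 mol %), acetone/H2O 10:1, 50 °C
Reagents that add atoms: water, O
Why: Mild acid-catalysed acetal hydrolysis frees the aldehyde without moving the exocyclic double bond or cleaving the acetate.

Step 7
Reactants: 13 methyl geranate (methyl (2E)-3,7-dimethylocta-2,6-dienoate)
Product: 14 methyl (2E)-3-methyl-6-oxohex-2-enoate
Conditions: O3, CH2Cl2/MeOH 5:1, Sudan Red 7B, −78 °C; then Me2S, −78 °C → rt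
Reagents that add atoms: ozone, [O-][O+]=O
Why: Chemoselective ozonolysis: the electron-rich trisubstituted C6=C7 alkene reacts far faster than the ester-conjugated C2=C3 alkene, so titration to the indicator end point cleaves only the isopropylidene terminus.

Step 8
Reactants: 14 methyl (2E)-3-methyl-6-oxohex-2-enoate; 15 (triphenylphosphoranylidene)acetaldehyde
Product: 16 methyl (2E,6E)-3-methyl-8-oxoocta-2,6-dienoate
Conditions: 15 (1.1 equiv), toluene, 80 °C
Reagents that add atoms: none
Why: Wittig olefination with the formyl-stabilised ylide gives the (E)-enal, and the saturated aldehyde reacts faster than the product enal, which limits double homologation.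

Step 9
Reactants: 12 [(1S,2S)-1-methyl-3-methylidene-2-(2-oxoethyl)cyclohexyl]methyl acetate; 16 methyl (2E,6E)-3-methyl-8-oxoocta-2,6-dienoate
Product: 18 methyl (2E)-5-[(1R,2R,3R,4aS,5S,8aS)-5-(acetoxymethyl)-2-formyl-3-hydroxy-5,8a-dimethyldecahydronaphthalen-1-yl]-3-methylpent-2-enoate (trans-decalin; side chain, formyl and hydroxyl all equatorial), via adduct enolate 17 (not isolated)
Conditions: Fe(acac)3 (30 mol %), PhSiH3 (2.5 equiv), 16 (3 equiv), EtOH/(CH2OH)2 5:1, 0 °C → rt
Reagents that add atoms: none
Why: Fe(acac)3 and phenylsilane form an iron hydride that transfers a hydrogen atom to the terminal carbon (C20) of the methylidene group of 12; the tertiary C10 radical adds to the β-carbon (C9) of enal 16 (Giese addition), the α-formyl radical is reduced by divalent iron to enolate 17, and 17 attacks the C7 aldehyde. The closest known reaction type is the iron-hydride-initiated radical conjugate addition–aldol (radical–polar crossover) annulation of an alkenyl aldehyde with an unsaturated carbonyl partner to a cyclohexane. Ring B closes by a 6-(enolexo)-exo-trig aldol. C10 is set by 1,2-induction: the cyclohexyl radical is attacked anti to the vicinal C5 arm and to the axial C4 methyl, so the new C9–C10 bond is equatorial and the fusion trans. C9 is expected to form with the C11 chain of the s-trans enal turned away from C5 and C4 in the early, open transition state, which gives the equatorial chain; this is the least secure element, and a C9 epimer would be removed at 18 or 20, whereas C8 and C7 (chair closure, both substituents equatorial) are erased in step 10. The step needs hydrogen-atom transfer to the 1,1-disubstituted alkene only and addition to the enal only, which the electron-rich nature of that alkene and the much lower acceptor quality of the β,β-disubstituted enoate should secure.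

Step 10
Reactants: 18 methyl (2E)-5-[(1R,2R,3R,4aS,5S,8aS)-5-(acetoxymethyl)-2-formyl-3-hydroxy-5,8a-dimethyldecahydronaphthalen-1-yl]-3-methylpent-2-enoate
Product: 20 methyl (2E)-5-[(1S,4aS,5S,8aR)-5-(acetoxymethyl)-2-formyl-5,8a-dimethyl-1,4,4a,5,6,7,8,8a-octahydronaphthalen-1-yl]-3-methylpent-2-enoate (C7=C8 enal), via mesylate 19 (not isolated)
Conditions: MsCl, Et3N, CH2Cl2, 0 °C; then DBU, 0 °C → rt
Reagents that add atoms: none
Why: Mesylation of the β-hydroxyl and E1cB elimination through the aldehyde enolate should give the conjugated C7=C8 enal from any C7/C8 diastereomer, while C9 is not acidic in the product and keeps its configuration.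

Step 11
Reactants: 20 methyl (2E)-5-[(1S,4aS,5S,8aR)-5-(acetoxymethyl)-2-formyl-5,8a-dimethyl-1,4,4a,5,6,7,8,8a-octahydronaphthalen-1-yl]-3-methylpent-2-enoate
Product: 21 methyl (2E)-5-[(1S,4aS,5S,8aR)-5-(acetoxymethyl)-2-(hydroxymethyl)-5,8a-dimethyl-1,4,4a,5,6,7,8,8a-octahydronaphthalen-1-yl]-3-methylpent-2-enoate
Conditions: NaBH4, CeCl3·7H2O, MeOH, −40 °C
Reagents that add atoms: none
Why: Luche reduction: NaBH4 with CeCl3 reduces the enal in the 1,2 sense to the primary allylic alcohol and leaves the enoate and the acetate untouched.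

Step 12
Reactants: 21 methyl (2E)-5-[(1S,4aS,5S,8aR)-5-(acetoxymethyl)-2-(hydroxymethyl)-5,8a-dimethyl-1,4,4a,5,6,7,8,8a-octahydronaphthalen-1-yl]-3-methylpent-2-enoate
Product: 22 methyl (2E)-5-[(1S,4aS,5S,8aR)-5-(acetoxymethyl)-2-{[(methoxycarbonyl)oxy]methyl}-5,8a-dimethyl-1,4,4a,5,6,7,8,8a-octahydronaphthalen-1-yl]-3-methylpent-2-enoate
Conditions: ClCO2Me, pyridine, DMAP (cat.), CH2Cl2, 0 °C → rt
Reagents that add atoms: methyl chloroformate, COC(=O)Cl
Why: Acylation of the primary allylic alcohol with the chloroformate gives the allylic carbonate, the leaving group for the palladium step.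

Step 13
Reactants: 22 methyl (2E)-5-[(1S,4aS,5S,8aR)-5-(acetoxymethyl)-2-{[(methoxycarbonyl)oxy]methyl}-5,8a-dimethyl-1,4,4a,5,6,7,8,8a-octahydronaphthalen-1-yl]-3-methylpent-2-enoate
Product: 23 methyl (2E)-5-[(1R,4aS,5S,8aS)-5-(acetoxymethyl)-5,8a-dimethyl-2-methylidene-1,2,4a,5,6,7,8,8a-octahydronaphthalen-1-yl]-3-methylpent-2-enoate (CNP0148290.1)
Conditions: Pd(OAc)2 (5 mol %), PBu3 (20 mol %), 1,4-dioxane, 100 °C
Reagents that add atoms: none
Why: Tsuji–Trost ionisation by zerovalent palladium gives the C17–C8–C7 π-allyl complex and methoxide, and since C8 bears no hydrogen the only β-hydrogens are on C6, so elimination can give only the C6=C7/C8=C17 diene, while the non-allylic acetate and the stereocentres are unaffected.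

Compound list
1 | 3-methylcyclohex-2-en-1-one | CC1=CC(=O)CCC1 | starting material
2 | (chloromethyl)dimethyl(phenyl)silane | C[Si](C)(CCl)c1ccccc1 | starting material
3 | allyl bromide (3-bromoprop-1-ene) | C=CCBr | starting material
4 | {[dimethyl(phenyl)silyl]methyl}magnesium chloride | C[Si](C)(C[Mg]Cl)c1ccccc1 | intermediate
5 | chloromagnesium (3S)-3-{[dimethyl(phenyl)silyl]methyl}-3-methylcyclohex-1-en-1-olate | Cl[Mg]OC1=C[C@@](C)(C[Si](C)(C)c2ccccc2)CCC1 | intermediate
6 | (2R,3S)-3-{[dimethyl(phenyl)silyl]methyl}-3-methyl-2-(prop-2-en-1-yl)cyclohexan-1-one | C=CC[C@@H]1[C@@](C)(C[Si](C)(C)c2ccccc2)CCCC1=O | intermediate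
7 | 2-[(1R,2S)-2-{[dimethyl(phenyl)silyl]methyl}-2-methyl-6-oxocyclohexyl]acetaldehyde | O=CC[C@@H]1[C@@](C)(C[Si](C)(C)c2ccccc2)CCCC1=O | intermediate
8 | (2R,3S)-2-(2,2-dimethoxyethyl)-3-{[dimethyl(phenyl)silyl]methyl}-3-methylcyclohexan-1-one | COC(OC)C[C@@H]1[C@@](C)(C[Si](C)(C)c2ccccc2)CCCC1=O | intermediate
9 | {[(1S,2S)-2-(2,2-dimethoxyethyl)-1-methyl-3-methylidenecyclohexyl]methyl}dimethyl(phenyl)silane | COC(OC)C[C@@H]1[C@@](C)(C[Si](C)(C)c2ccccc2)CCCC1=C | intermediate
10 | [(1S,2S)-2-(2,2-dimethoxyethyl)-1-methyl-3-methylidenecyclohexyl]methanol | COC(OC)C[C@@H]1[C@@](C)(CO)CCCC1=C | intermediate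
11 | [(1S,2S)-2-(2,2-dimethoxyethyl)-1-methyl-3-methylidenecyclohexyl]methyl acetate | COC(OC)C[C@@H]1[C@@](C)(COC(C)=O)CCCC1=C | intermediate
12 | [(1S,2S)-1-methyl-3-methylidene-2-(2-oxoethyl)cyclohexyl]methyl acetate | O=CC[C@@H]1[C@@](C)(COC(C)=O)CCCC1=C | intermediate
13 | methyl geranate, methyl (2E)-3,7-dimethylocta-2,6-dienoate | CC(C)=CCC/C(C)=C/C(=O)OC | starting material
14 | methyl (2E)-3-methyl-6-oxohex-2-enoate | O=CCC/C(C)=C/C(=O)OC | intermediate
15 | (triphenylphosphoranylidene)acetaldehyde | O=CC=P(c1ccccc1)(c1ccccc1)c1ccccc1 | starting material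
16 | methyl (2E,6E)-3-methyl-8-oxoocta-2,6-dienoate | O=C/C=C/CC/C(C)=C/C(=O)OC | intermediate
17 | C9–C10-linked conjugate adduct of 12 and 16 as its aldehyde enolate (O–C17=C8), C7 aldehyde still free, configuration at C4, C5, C9 and C10 as in 18 | O=CC[C@@H]1[C@@](C)(COC(C)=O)CCC[C@@]1(C)[C@@H](C=C[O-])CC/C(C)=C/C(=O)OC | intermediate
18 | methyl (2E)-5-[(1R,2R,3R,4aS,5S,8aS)-5-(acetoxymethyl)-2-formyl-3-hydroxy-5,8a-dimethyldecahydronaphthalen-1-yl]-3-methylpent-2-enoate | O=C[C@H]1[C@H](O)C[C@@H]2[C@@](C)(COC(C)=O)CCC[C@@]2(C)[C@@H]1CC/C(C)=C/C(=O)OC | intermediate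
19 | methyl (2E)-5-[(1R,2R,3R,4aS,5S,8aS)-5-(acetoxymethyl)-2-formyl-3-(methanesulfonyloxy)-5,8a-dimethyldecahydronaphthalen-1-yl]-3-methylpent-2-enoate | O=C[C@H]1[C@H](OS(C)(=O)=O)C[C@@H]2[C@@](C)(COC(C)=O)CCC[C@@]2(C)[C@@H]1CC/C(C)=C/C(=O)OC | intermediate
20 | methyl (2E)-5-[(1S,4aS,5S,8aR)-5-(acetoxymethyl)-2-formyl-5,8a-dimethyl-1,4,4a,5,6,7,8,8a-octahydronaphthalen-1-yl]-3-methylpent-2-enoate | O=CC1=CC[C@@H]2[C@@](C)(COC(C)=O)CCC[C@@]2(C)[C@@H]1CC/C(C)=C/C(=O)OC | intermediate
21 | methyl (2E)-5-[(1S,4aS,5S,8aR)-5-(acetoxymethyl)-2-(hydroxymethyl)-5,8a-dimethyl-1,4,4a,5,6,7,8,8a-octahydronaphthalen-1-yl]-3-methylpent-2-enoate | OCC1=CC[C@@H]2[C@@](C)(COC(C)=O)CCC[C@@]2(C)[C@@H]1CC/C(C)=C/C(=O)OC | intermediate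
22 | methyl (2E)-5-[(1S,4aS,5S,8aR)-5-(acetoxymethyl)-2-{[(methoxycarbonyl)oxy]methyl}-5,8a-dimethyl-1,4,4a,5,6,7,8,8a-octahydronaphthalen-1-yl]-3-methylpent-2-enoate | COC(=O)OCC1=CC[C@@H]2[C@@](C)(COC(C)=O)CCC[C@@]2(C)[C@@H]1CC/C(C)=C/C(=O)OC | intermediate
23 | methyl (2E)-5-[(1R,4aS,5S,8aS)-5-(acetoxymethyl)-5,8a-dimethyl-2-methylidene-1,2,4a,5,6,7,8,8a-octahydronaphthalen-1-yl]-3-methylpent-2-enoate | C=C1C=C[C@@H]2[C@@](C)(COC(C)=O)CCC[C@@]2(C)[C@@H]1CC/C(C)=C/C(=O)OC | target

Total step count: 13. Longest linear sequence: 11 steps (steps 1–6, then 9–13); the side-chain branch (steps 7 and 8) joins at step 9.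

Steps most likely to fail

Step 9. The open transition state of the intermolecular radical addition may give poor facial selectivity at C9, and conjugate reduction of the enal by the iron hydride may compete. The fallback takes the stereogenic event out of the radical step by using an ynal and sets C9 afterwards by intramolecular hydrogen delivery; it sets out from 14 and 12 and comes back at 23. Ohira–Bestmann homologation of 14 (dimethyl (1-diazo-2-oxopropyl)phosphonate, K2CO3, MeOH) would give methyl (2E)-3-methylhept-2-en-6-ynoate F1. Deprotonation of the alkyne with one equivalent of n-BuLi (THF, −78 °C), which should be much faster than attack on the hindered conjugated ester, and formylation with DMF would give the ynal methyl (2E)-3-methyl-8-oxooct-2-en-6-ynoate F2. Under the conditions of step 9, 12 and F2 should give the 7-hydroxy-8-ene-8-carbaldehyde F3 (radical addition to the alkyne carbon C9, reduction of the α-formylvinyl radical to the allenolate, aldol closure), in which C9 is trigonal. Condensation with TsNHNH2 would give the tosylhydrazone F4. Reduction with catecholborane and warming with NaOAc·3H2O should give the allylic diazene, which loses nitrogen while its hydrogen moves to C9 and the double bond shifts to C8=C17 (reductive allylic transposition). The hydrogen should enter the C9 face anti to the axial C10 methyl, so the chain becomes equatorial and the 7-hydroxy-8(17)-ene F5 results. Its methyl carbonate F6 (ClCO2Me, pyridine) ionises to the same π-allyl palladium complex as 22 and should give 23 under the conditions of step 13.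

Step 1. Facial control in the alkylation of enolate 5 may be incomplete (allyl entering syn to the silylmethyl group), and polyallylation may occur. The fallback replaces the substrate-controlled alkylation by a catalyst-controlled palladium allylation; it sets out from 1 and 2 and comes back at 6. The conjugate addition is run as in step 1, but enolate 5 is trapped on oxygen with allyl chloroformate (THF, −78 °C) to give allyl (3S)-3-{[dimethyl(phenyl)silyl]methyl}-3-methylcyclohex-1-en-1-yl carbonate F7. Pd2(dba)3 with 4-tert-butyl-2-[2-(diphenylphosphino)phenyl]-4,5-dihydrooxazole (enantiomer matched to the anti approach; toluene, rt) then effects decarboxylative allylation to 6. The bulky π-allyl palladium enolate should be more sensitive to the silylmethyl group than allyl bromide, and the ligand reinforces the facial preference.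

Step 13. The π-allyl complex may be captured by methoxide to give allylic methyl ethers, or a palladium hydride may move the new diene into the ring. The fallback is a metal-free 1,4-dehydration through a sulfenate–sulfoxide rearrangement; it sets out from 21 and comes back at 23. 2,4-Dinitrobenzenesulfenyl chloride and Et3N (CH2Cl2, 0 °C) would give the allylic 2,4-dinitrobenzenesulfenate F8, which undergoes [2,3]-sigmatropic rearrangement to the C7 allylic sulfoxide F9 with C8=C17 in place. Warming in 1,2-dichloroethane (80 °C) should cause syn elimination of the arenesulfenic acid with a C6 hydrogen, the only β-hydrogen available, to give 23.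

Further compounds
F1 | step 9 | methyl (2E)-3-methylhept-2-en-6-ynoate | C#CCC/C(C)=C/C(=O)OC
F2 | step 9 | methyl (2E)-3-methyl-8-oxooct-2-en-6-ynoate | O=CC#CCC/C(C)=C/C(=O)OC
F3 | step 9 | 7-hydroxy-8-ene-8-carbaldehyde annulation product (C8=C9 double bond, C7 epimers) | O=CC=1C(O)C[C@@H]2[C@@](C)(COC(C)=O)CCC[C@@]2(C)C=1CC/C(C)=C/C(=O)OC
F4 | step 9 | tosylhydrazone of F3 | Cc1ccc(cc1)S(=O)(=O)NN=CC=1C(O)C[C@@H]2[C@@](C)(COC(C)=O)CCC[C@@]2(C)C=1CC/C(C)=C/C(=O)OC
F5 | step 9 | 7-hydroxy-8(17)-ene (7-hydroxy-6,7-dihydro analogue of 23, C7 epimers) | C=C1C(O)C[C@@H]2[C@@](C)(COC(C)=O)CCC[C@@]2(C)[C@@H]1CC/C(C)=C/C(=O)OC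
F6 | step 9 | methyl carbonate of F5 | C=C1C(OC(=O)OC)C[C@@H]2[C@@](C)(COC(C)=O)CCC[C@@]2(C)[C@@H]1CC/C(C)=C/C(=O)OC
F7 | step 1 | allyl (3S)-3-{[dimethyl(phenyl)silyl]methyl}-3-methylcyclohex-1-en-1-yl carbonate | C=CCOC(=O)OC1=C[C@@](C)(C[Si](C)(C)c2ccccc2)CCC1
F8 | step 13 | 2,4-dinitrobenzenesulfenate of 21 (S–O–C17) | [O-][N+](=O)c1ccc(SOCC2=CC[C@@H]3[C@@](C)(COC(C)=O)CCC[C@@]3(C)[C@@H]2CC/C(C)=C/C(=O)OC)c([N+](=O)[O-])c1
F9 | step 13 | C7 allylic 2,4-dinitrophenyl sulfoxide with C8=C17 (epimers at C7 and sulfur) | C=C1C(S(=O)c3ccc(cc3[N+](=O)[O-])[N+](=O)[O-])C[C@@H]2[C@@](C)(COC(C)=O)CCC[C@@]2(C)[C@@H]1CC/C(C)=C/C(=O)OC
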